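**Retrosynthetic overview**
1. The target comes from a tri-O-silylated 14-membered carbocycle by selective desilylation, diacetylation and final desilylation. The ring is closed last, at the C11–C12 diene σ-bond, by an intramolecular palladium-catalysed alkenylstannane/alkenyl iodide (Stille) coupling.
2. The seco precursor comes from a Z-selective Wittig olefination (C2=C3) of an α,β-bis(silyloxy) methyl ketone (C12–C14, C1, C2) with a C3–C11 phosphonium ylide.
3. The ketone comes from a catalytic direct syn-aldol of hydroxyacetone (C1–C14 bond, both acetoxy-bearing stereocentres) with a (Z)-β-iodo enal, itself made by copper-catalysed anti-carbomagnesiation/iodination of propargyl alcohol.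
4. The ylide comes from CBS reduction (C5) of an enone assembled by cross-metathesis (C6=C7) of an (E)-iododiene (zirconium-catalysed methylalumination of hex-1-en-5-yne) with a chloroethyl isopropenyl ketone.
5. Ring order: there is one carbocycle only, formed in step 13.

Assumption and locants: ring carbons are numbered C1–C14 in the order of the target SMILES (C1 = first AcO–CH, C2(Me)=C3, C4, C5(OH), C6(Me)=C7, C8, C9, C10(Me)=C11, C12=C13(i-Pr), C14 = second AcO–CH); these locants are used in all macrocycle names, and the target is (1R,5S,14R; 2Z,6E,10E,12Z).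

**Route**

Step 1
Reactants: 1 prop-2-yn-1-ol
Product: 3 (2Z)-3-iodo-2-(propan-2-yl)prop-2-en-1-ol, via cyclic alkenylmagnesium alkoxide 2 (not isolated)
Conditions: i-PrMgCl (3 equiv), CuI (10 mol%), THF, −10 °C to rt; then I2, THF, −40 to 0 °C
Reagents that add atoms: isopropylmagnesium chloride CC(C)[Mg]Cl; iodine II
Why: Copper-catalysed anti-carbomagnesiation of the propargylic alkoxide puts i-Pr on the internal carbon and Mg on the terminal carbon inside a five-membered chelate, so iodinolysis with retention gives the iodide cis to CH2OH, which is the C12=C13 geometry of the target.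

Step 2
Reactants: 3 (2Z)-3-iodo-2-(propan-2-yl)prop-2-en-1-ol
Product: 4 (2Z)-2-(iodomethylidene)-3-methylbutanal
Conditions: MnO2 (15 equiv), CH2Cl2, rt, dark
Reagents that add atoms: none
Why: Heterogeneous allylic oxidation with MnO2 is neutral and mild, so the Z-iodoalkene is kept; the aldehyde is used at once.

Step 3
Reactants: 4 (2Z)-2-(iodomethylidene)-3-methylbutanal; 5 1-hydroxypropan-2-one
Product: 6 (3S,4R,5Z)-3,4-dihydroxy-6-iodo-5-(propan-2-yl)hex-5-en-2-one
Conditions: (S,S)-ProPhenol (10 mol%), Et2Zn (20 mol%), 4 Å MS, THF, −30 °C, hydroxyacetone in twofold excess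
Reagents that add atoms: none
Why: Proposed new method: a dinuclear zinc–ProPhenol-catalysed direct syn-aldol addition of unprotected hydroxyacetone to a (Z)-β-iodo-α-branched enal, in which every atom of 4 and of one molecule of 5 ends up in 6, one zinc holds hydroxyacetone as a five-membered Z-enediolate chelate (deprotonation at the hydroxylated carbon) and the second zinc binds the non-enolisable aldehyde 4, so that a closed bimetallic transition state gives the syn-diol and the (S,S)-ligand pocket sets C1 and C14 as (3S,4R) in 6; the closest known reaction type is the ProPhenol direct aldol of α-hydroxy aryl ketones (and the amine-catalysed syn-aldol of hydroxyacetone with aryl aldehydes), here extended to a new donor–acceptor pair.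

Step 4
Reactants: 6 (3S,4R,5Z)-3,4-dihydroxy-6-iodo-5-(propan-2-yl)hex-5-en-2-one
Product: 7 (3S,4R,5Z)-6-iodo-5-(propan-2-yl)-3,4-bis(triethylsilyloxy)hex-5-en-2-one
Conditions: TESOTf (2.5 equiv), 2,6-lutidine, CH2Cl2, −78 °C
Reagents that add atoms: triethylsilyl trifluoromethanesulfonate CC[Si](CC)(CC)OS(=O)(=O)C(F)(F)F
Why: Silyl triflate with a hindered base silylates both secondary alcohols at low temperature faster than it enolises the ketone, which blocks retro-aldol and gives the α-alkoxy ketone needed for the Wittig step.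

Step 5
Reactants: 7 (3S,4R,5Z)-6-iodo-5-(propan-2-yl)-3,4-bis(triethylsilyloxy)hex-5-en-2-one
Product: 8 (3S,4R,5Z)-5-(propan-2-yl)-3,4-bis(triethylsilyloxy)-6-(trimethylstannyl)hex-5-en-2-one
Conditions: Me3SnSnMe3 (1.5 equiv), Pd(PPh3)4 (5 mol%), toluene, 80 °C
Reagents that add atoms: hexamethylditin C[Sn](C)(C)[Sn](C)(C)C
Why: Palladium-catalysed iodine–tin exchange (oxidative addition of zerovalent palladium, transmetalation with the ditin, reductive elimination) retains the Z-alkene and tolerates the ketone and silyl ethers.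

Step 6
Reactants: 9 3-chloropropanoyl chloride
Product: 10 5-chloro-2-methylpent-1-en-3-one
Conditions: CH2=C(CH3)MgBr (1.0 equiv), CuI (5 mol%), THF, −78 °C
Reagents that add atoms: isopropenylmagnesium bromide C=C(C)[Mg]Br
Why: Copper-catalysed acylation of a Grignard reagent by an acid chloride at −78 °C stops at the ketone, and the β-chloride survives the cold, non-basic work-up.

Step 7
Reactants: 11 hex-1-en-5-yne
Product: 13 (1E)-1-iodo-2-methylhexa-1,5-diene, via alkenylalane 12 (not isolated)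
Conditions: AlMe3 (2 equiv), Cp2ZrCl2 (20 mol%), CH2Cl2, 0 °C to rt; then I2, THF, −30 °C
Reagents that add atoms: trimethylaluminium C[Al](C)C; iodine II
Why: Negishi zirconium-catalysed carboalumination adds Me and Al syn across the terminal alkyne only (the alkene is inert), and iodinolysis with retention gives the E-iodide, which is the C10=C11 geometry.

Step 8
Reactants: 13 (1E)-1-iodo-2-methylhexa-1,5-diene; 10 5-chloro-2-methylpent-1-en-3-one
Product: 14 (4E,8E)-1-chloro-9-iodo-4,8-dimethylnona-4,8-dien-3-one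
Conditions: second-generation Hoveyda–Grubbs catalyst [RuCl2(H2IMes)(=CH-C6H4-2-O-i-Pr)] (5 mol%), CH2Cl2, 40 °C, enone in threefold excess
Reagents that add atoms: none
Why: Cross-metathesis of the monosubstituted alkene with the 1,1-disubstituted enone gives the thermodynamically favoured E-trisubstituted enone (C6=C7), while the trisubstituted alkenyl iodide does not take part.

Step 9
Reactants: 14 (4E,8E)-1-chloro-9-iodo-4,8-dimethylnona-4,8-dien-3-one
Product: 15 (3S,4E,8E)-1-chloro-9-iodo-4,8-dimethylnona-4,8-dien-3-ol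
Conditions: (R)-2-methyl-CBS-oxazaborolidine (20 mol%), catecholborane (1.5 equiv), toluene, −78 °C
Reagents that add atoms: none
Why: Corey–Bakshi–Shibata reduction treats the α-methylalkenyl group as the large and CH2CH2Cl as the small substituent, so the (R)-catalyst delivers hydride to give the (S)-allylic alcohol, which is the C5 stereocentre, by 1,2-reduction only.

Step 10
Reactants: 15 (3S,4E,8E)-1-chloro-9-iodo-4,8-dimethylnona-4,8-dien-3-ol
Product: 16 tert-butyl{[(3S,4E,8E)-1-chloro-9-iodo-4,8-dimethylnona-4,8-dien-3-yl]oxy}dimethylsilane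
Conditions: TBSOTf (1.3 equiv), 2,6-lutidine, CH2Cl2, −78 to 0 °C
Reagents that add atoms: tert-butyldimethylsilyl trifluoromethanesulfonate CC(C)(C)[Si](C)(C)OS(=O)(=O)C(F)(F)F
Why: Standard silylation of the secondary allylic alcohol gives an ether that survives ylide formation and is more robust than the two triethylsilyl ethers removed in step 14.

Step 11
Reactants: 16 tert-butyl{[(3S,4E,8E)-1-chloro-9-iodo-4,8-dimethylnona-4,8-dien-3-yl]oxy}dimethylsilane
Product: 17 {(3S,4E,8E)-3-[tert-butyl(dimethyl)silyl]oxy-9-iodo-4,8-dimethylnona-4,8-dien-1-yl}triphenylphosphonium iodide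
Conditions: PPh3 (1.5 equiv), NaI (1.2 equiv), MeCN, 80 °C
Reagents that add atoms: triphenylphosphine c1ccccc1P(c1ccccc1)c1ccccc1; sodium iodide [Na+].[I-]
Why: Finkelstein exchange followed by SN2 quaternisation of PPh3 at the primary carbon gives the phosphonium salt; the alkenyl iodide does not react with PPh3 without a metal catalyst.

Step 12
Reactants: 17 {(3S,4E,8E)-3-[tert-butyl(dimethyl)silyl]oxy-9-iodo-4,8-dimethylnona-4,8-dien-1-yl}triphenylphosphonium iodide; 8 (3S,4R,5Z)-5-(propan-2-yl)-3,4-bis(triethylsilyloxy)-6-(trimethylstannyl)hex-5-en-2-one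
Product: 19 (1E,5E,7S,9Z,11R,12R,13Z)-7-[tert-butyl(dimethyl)silyl]oxy-1-iodo-2,6,10-trimethyl-13-(propan-2-yl)-11,12-bis(triethylsilyloxy)-14-(trimethylstannyl)tetradeca-1,5,9,13-tetraene, via phosphonium ylide 18 (not isolated)
Conditions: NaN(SiMe3)2 (1.0 equiv), THF, −78 to 0 °C; then 8, −78 °C to rt
Reagents that add atoms: none
Why: Still-type Wittig olefination of an α-alkoxy methyl ketone with a non-stabilised ylide under lithium-free conditions gives the Z-trisubstituted alkene (C1 and C4 cis, C2=C3), and the γ-silyloxy group of the ylide cannot eliminate.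

Step 13
Reactants: 19 (1E,5E,7S,9Z,11R,12R,13Z)-7-[tert-butyl(dimethyl)silyl]oxy-1-iodo-2,6,10-trimethyl-13-(propan-2-yl)-11,12-bis(triethylsilyloxy)-14-(trimethylstannyl)tetradeca-1,5,9,13-tetraene
Product: 20 (1R,2Z,5S,6E,10E,12Z,14R)-5-[tert-butyl(dimethyl)silyl]oxy-2,6,10-trimethyl-13-(propan-2-yl)-1,14-bis(triethylsilyloxy)cyclotetradeca-2,6,10,12-tetraene
Conditions: Pd2(dba)3 (10 mol%), AsPh3 (40 mol%), NMP, 40 °C, 1 mM, slow addition
Reagents that add atoms: none
Why: Macrocyclising Migita–Kosugi–Stille coupling (oxidative addition of zerovalent palladium into the E-alkenyl iodide, tin-to-palladium transmetalation of the Z-alkenylstannane, reductive elimination) forms the C11–C12 bond and the 14-membered ring with retention at both alkenes, and high dilution suppresses oligomers.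

Step 14
Reactants: 20 (1R,2Z,5S,6E,10E,12Z,14R)-5-[tert-butyl(dimethyl)silyl]oxy-2,6,10-trimethyl-13-(propan-2-yl)-1,14-bis(triethylsilyloxy)cyclotetradeca-2,6,10,12-tetraene
Product: 21 (1R,2Z,5S,6E,10E,12Z,14R)-5-[tert-butyl(dimethyl)silyl]oxy-2,6,10-trimethyl-13-(propan-2-yl)cyclotetradeca-2,6,10,12-tetraene-1,14-diol
Conditions: HF·pyridine, pyridine, THF, 0 °C
Reagents that add atoms: none
Why: Buffered HF·pyridine cleaves triethylsilyl ethers far faster than the secondary tert-butyldimethylsilyl ether and is not acidic enough to ionise the dienylic C14–O bond.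

Step 15
Reactants: 21 (1R,2Z,5S,6E,10E,12Z,14R)-5-[tert-butyl(dimethyl)silyl]oxy-2,6,10-trimethyl-13-(propan-2-yl)cyclotetradeca-2,6,10,12-tetraene-1,14-diol
Product: 22 (1R,2Z,5S,6E,10E,12Z,14R)-5-[tert-butyl(dimethyl)silyl]oxy-2,6,10-trimethyl-13-(propan-2-yl)cyclotetradeca-2,6,10,12-tetraene-1,14-diyl diacetate
Conditions: Ac2O (4 equiv), pyridine, DMAP (cat.), CH2Cl2, rt
Reagents that add atoms: acetic anhydride CC(=O)OC(C)=O
Why: DMAP-catalysed acylation esterifies both secondary allylic alcohols with retention while C5–O stays silylated.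

Step 16
Reactants: 22 (1R,2Z,5S,6E,10E,12Z,14R)-5-[tert-butyl(dimethyl)silyl]oxy-2,6,10-trimethyl-13-(propan-2-yl)cyclotetradeca-2,6,10,12-tetraene-1,14-diyl diacetate
Product: 23 (1R,2Z,5S,6E,10E,12Z,14R)-5-hydroxy-2,6,10-trimethyl-13-(propan-2-yl)cyclotetradeca-2,6,10,12-tetraene-1,14-diyl diacetate
Conditions: HF·pyridine, THF, 0 °C to rt
Reagents that add atoms: none
Why: Fluoride-mediated desilylation under non-basic conditions frees the C5 alcohol without acetyl migration or ester cleavage.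

**Compound list**
1 | prop-2-yn-1-ol | C#CCO | starting material
2 | 4-(propan-2-yl)-5H-1,2-oxamagnesole (cyclic alkenylmagnesium alkoxide) | CC(C)C1=C[Mg]OC1 | intermediate (not isolated)
3 | (2Z)-3-iodo-2-(propan-2-yl)prop-2-en-1-ol | OC/C(=C\I)C(C)C | intermediate
4 | (2Z)-2-(iodomethylidene)-3-methylbutanal | O=C/C(=C\I)C(C)C | intermediate
5 | 1-hydroxypropan-2-one | CC(=O)CO | starting material
6 | (3S,4R,5Z)-3,4-dihydroxy-6-iodo-5-(propan-2-yl)hex-5-en-2-one | CC(=O)[C@@H](O)[C@H](O)/C(=C\I)C(C)C | intermediate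
7 | (3S,4R,5Z)-6-iodo-5-(propan-2-yl)-3,4-bis(triethylsilyloxy)hex-5-en-2-one | CC(=O)[C@@H](O[Si](CC)(CC)CC)[C@H](O[Si](CC)(CC)CC)/C(=C\I)C(C)C | intermediate
8 | (3S,4R,5Z)-5-(propan-2-yl)-3,4-bis(triethylsilyloxy)-6-(trimethylstannyl)hex-5-en-2-one | CC(=O)[C@@H](O[Si](CC)(CC)CC)[C@H](O[Si](CC)(CC)CC)/C(=C\[Sn](C)(C)C)C(C)C | intermediate
9 | 3-chloropropanoyl chloride | ClCCC(Cl)=O | starting material
10 | 5-chloro-2-methylpent-1-en-3-one | C=C(C)C(=O)CCCl | intermediate
11 | hex-1-en-5-yne | C=CCCC#C | starting material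
12 | dimethyl[(1E)-2-methylhexa-1,5-dien-1-yl]alane | C=CCC/C(C)=C/[Al](C)C | intermediate (not isolated)
13 | (1E)-1-iodo-2-methylhexa-1,5-diene | C=CCC/C(C)=C/I | intermediate
14 | (4E,8E)-1-chloro-9-iodo-4,8-dimethylnona-4,8-dien-3-one | ClCCC(=O)/C(C)=C/CC/C(C)=C/I | intermediate
15 | (3S,4E,8E)-1-chloro-9-iodo-4,8-dimethylnona-4,8-dien-3-ol | ClCC[C@H](O)/C(C)=C/CC/C(C)=C/I | intermediate
16 | tert-butyl{[(3S,4E,8E)-1-chloro-9-iodo-4,8-dimethylnona-4,8-dien-3-yl]oxy}dimethylsilane | ClCC[C@H](O[Si](C)(C)C(C)(C)C)/C(C)=C/CC/C(C)=C/I | intermediate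
17 | {(3S,4E,8E)-3-[tert-butyl(dimethyl)silyl]oxy-9-iodo-4,8-dimethylnona-4,8-dien-1-yl}triphenylphosphonium iodide | c1ccccc1[P+](c1ccccc1)(c1ccccc1)CC[C@H](O[Si](C)(C)C(C)(C)C)/C(C)=C/CC/C(C)=C/I.[I-] | intermediate
18 | {(3S,4E,8E)-3-[tert-butyl(dimethyl)silyl]oxy-9-iodo-4,8-dimethylnona-4,8-dien-1-ylidene}triphenyl-λ5-phosphane (ylide) | c1ccccc1P(c1ccccc1)(c1ccccc1)=CC[C@H](O[Si](C)(C)C(C)(C)C)/C(C)=C/CC/C(C)=C/I | intermediate (not isolated)
19 | (1E,5E,7S,9Z,11R,12R,13Z)-7-[tert-butyl(dimethyl)silyl]oxy-1-iodo-2,6,10-trimethyl-13-(propan-2-yl)-11,12-bis(triethylsilyloxy)-14-(trimethylstannyl)tetradeca-1,5,9,13-tetraene | C[Sn](C)(C)/C=C(/C(C)C)[C@@H](O[Si](CC)(CC)CC)[C@H](O[Si](CC)(CC)CC)/C(C)=C\C[C@H](O[Si](C)(C)C(C)(C)C)/C(C)=C/CC/C(C)=C/I | intermediate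
20 | (1R,2Z,5S,6E,10E,12Z,14R)-5-[tert-butyl(dimethyl)silyl]oxy-2,6,10-trimethyl-13-(propan-2-yl)-1,14-bis(triethylsilyloxy)cyclotetradeca-2,6,10,12-tetraene | CC[Si](CC)(CC)O[C@@H]1/C(C)=C\C[C@H](O[Si](C)(C)C(C)(C)C)/C(C)=C/CC/C(C)=C/C=C(/C(C)C)[C@H]1O[Si](CC)(CC)CC | intermediate
21 | (1R,2Z,5S,6E,10E,12Z,14R)-5-[tert-butyl(dimethyl)silyl]oxy-2,6,10-trimethyl-13-(propan-2-yl)cyclotetradeca-2,6,10,12-tetraene-1,14-diol | O[C@@H]1/C(C)=C\C[C@H](O[Si](C)(C)C(C)(C)C)/C(C)=C/CC/C(C)=C/C=C(/C(C)C)[C@H]1O | intermediate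
22 | (1R,2Z,5S,6E,10E,12Z,14R)-5-[tert-butyl(dimethyl)silyl]oxy-2,6,10-trimethyl-13-(propan-2-yl)cyclotetradeca-2,6,10,12-tetraene-1,14-diyl diacetate | CC(=O)O[C@@H]1/C(C)=C\C[C@H](O[Si](C)(C)C(C)(C)C)/C(C)=C/CC/C(C)=C/C=C(/C(C)C)[C@H]1OC(C)=O | intermediate
23 | (1R,2Z,5S,6E,10E,12Z,14R)-5-hydroxy-2,6,10-trimethyl-13-(propan-2-yl)cyclotetradeca-2,6,10,12-tetraene-1,14-diyl diacetate | CC(=O)O[C@@H]1/C(C)=C\C[C@H](O)/C(C)=C/CC/C(C)=C/C=C(/C(C)C)[C@H]1OC(C)=O | target

**Step count**
Total step count: 16. Longest linear sequence: 10 steps (steps 1–5 then 12–16; equally steps 6, 8–16 or steps 7–16).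

**Steps most likely to fail, with fallbacks**

Step 3 (the proposed new aldol). Risks are enolisation of hydroxyacetone on the methyl side, Z-to-E isomerisation or addition–elimination at the β-iodo enal, and the sense of induction. The (S,S)-ligand is chosen by analogy with the α-hydroxy aryl ketone series and I am not certain of it; it must be checked on 6 (Mosher esters), and (R,R)-ProPhenol is used if the sense is reversed. The fallback uses known chemistry, sets out from aldehyde 4 and comes back at diol ketone 6. A boron-mediated Evans syn-glycolate aldol of 4 with the known reagent (4S)-4-benzyl-3-{[(4-methoxybenzyl)oxy]acetyl}-1,3-oxazolidin-2-one (n-Bu2BOTf, Et3N, CH2Cl2, −78 to 0 °C) gives the syn-aldol imide F1. Transamidation (MeONHMe·HCl, AlMe3, CH2Cl2) gives the Weinreb amide F2 and releases the auxiliary. MeMgBr (3 equiv, THF, −20 °C) gives the PMB-protected hydroxy methyl ketone F3. DDQ in CH2Cl2/pH 7 buffer removes the PMB group to give 6.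

Step 12 (Wittig). Risks are enolisation, C1 epimerisation or β-elimination of the hindered α,β-bis(silyloxy) ketone by the basic ylide, and incomplete Z-selectivity. The fallback sets out from chloride 16 and ketone 8 and comes back at 19 by a stepwise Horner–Wittig olefination. Arbuzov reaction of 16 with ethyl diphenylphosphinite (NaI cat., 120 °C) gives the alkyldiphenylphosphine oxide F4. Deprotonation with LiN(i-Pr)2 (THF, −78 °C) and addition to 8 gives the β-hydroxy phosphine oxide F5, whose Z-productive diastereomers (the one drawn and its C9,C10-bis-epimer) are separated from the others by chromatography. NaH in DMF then causes stereospecific syn-elimination of diphenylphosphinate to give geometrically pure 19.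

Step 13 (Stille macrocyclisation). Risks are slow transmetalation of the hindered Z-alkenylstannane, protodestannylation and oligomerisation. The fallback changes the ring-closing reaction type; it sets out from iodide 7 (before stannylation) and ylide 18 and comes back at macrocycle 20. Wittig reaction of 7 with 18 under the conditions of step 12 gives the seco bis(alkenyl iodide) F6. Stoichiometric zerovalent nickel (Ni(cod)2, PPh3, DMF, 45 °C, high dilution) then closes the ring by intramolecular reductive alkenyl–alkenyl coupling with retention of both alkene geometries to give 20.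

**Further compounds**
F1 | step 3 | (4S)-4-benzyl-3-[(2S,3R,4Z)-3-hydroxy-5-iodo-2-[(4-methoxyphenyl)methoxy]-4-(propan-2-yl)pent-4-enoyl]-1,3-oxazolidin-2-one | O=C1OC[C@H](Cc2ccccc2)N1C(=O)[C@@H](OCc1ccc(OC)cc1)[C@H](O)/C(=C\I)C(C)C
F2 | step 3 | (2S,3R,4Z)-3-hydroxy-5-iodo-N-methoxy-2-[(4-methoxyphenyl)methoxy]-N-methyl-4-(propan-2-yl)pent-4-enamide | CON(C)C(=O)[C@@H](OCc1ccc(OC)cc1)[C@H](O)/C(=C\I)C(C)C
F3 | step 3 | (3S,4R,5Z)-4-hydroxy-6-iodo-3-[(4-methoxyphenyl)methoxy]-5-(propan-2-yl)hex-5-en-2-one | CC(=O)[C@@H](OCc1ccc(OC)cc1)[C@H](O)/C(=C\I)C(C)C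
F4 | step 12 | {(3S,4E,8E)-3-[tert-butyl(dimethyl)silyl]oxy-9-iodo-4,8-dimethylnona-4,8-dien-1-yl}diphenylphosphane oxide | O=P(c1ccccc1)(c1ccccc1)CC[C@H](O[Si](C)(C)C(C)(C)C)/C(C)=C/CC/C(C)=C/I
F5 | step 12 | (1E,5E,7S,9R,10S,11S,12R,13Z)-7-[tert-butyl(dimethyl)silyl]oxy-9-(diphenylphosphoryl)-1-iodo-2,6,10-trimethyl-13-(propan-2-yl)-11,12-bis(triethylsilyloxy)-14-(trimethylstannyl)tetradeca-1,5,13-trien-10-ol | C[Sn](C)(C)/C=C(/C(C)C)[C@@H](O[Si](CC)(CC)CC)[C@H](O[Si](CC)(CC)CC)[C@](C)(O)[C@H](P(=O)(c1ccccc1)c1ccccc1)C[C@H](O[Si](C)(C)C(C)(C)C)/C(C)=C/CC/C(C)=C/I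
F6 | step 13 | (1E,5E,7S,9Z,11R,12R,13Z)-7-[tert-butyl(dimethyl)silyl]oxy-1,14-diiodo-2,6,10-trimethyl-13-(propan-2-yl)-11,12-bis(triethylsilyloxy)tetradeca-1,5,9,13-tetraene | I/C=C(/C(C)C)[C@@H](O[Si](CC)(CC)CC)[C@H](O[Si](CC)(CC)CC)/C(C)=C\C[C@H](O[Si](C)(C)C(C)(C)C)/C(C)=C/CC/C(C)=C/I
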